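**Plan**

Numbering used here: ring A (eight-membered) = C-1 (CH–OAc), C-2, C-3 (CH–CH3), C-4, C-5, C-6, C-7, C-8 (CH carrying the side chain, C-1′ onward); ring B (butenolide) = C-6, C-7, C-11 (C=O), O, C-10; ring C (cyclopropane) = C-4, C-5, C-9.
Retrosynthesis: acetate ⇒ C-1 ketone ⇒ C-1/C-8 enol thioether; ring B ⇒ C-6 enol triflate + hydroxymethylstannane; then the ring-A bonds C-6–C-7 and C-8–C-1 are cut together, which removes C-7/C-8 (with C-11 and the side chain) as a 2-alkynoate and rejoins C-6 to C-1 as a cyclohexanone.
Enabling feature: C-7 and C-8 are adjacent ring-A carbons lying between a carbonyl-level carbon (C-6, whose other neighbour C-5 is a non-enolisable cyclopropane carbon) and an oxygenated, enolisable carbon (C-1); ring A is therefore a 5-methylbicyclo[4.1.0]heptan-2-one with an alkyne inserted into its C(=O)–Cα bond.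
Forward: ring C is built on a six-membered enone, the α-carbon is sulfenylated (activating group and latent C-1 carbonyl), ring A arises by enolate–ynoate conjugate addition/aldol/fragmentation with triflate trapping, ring B by Stille coupling and lactonisation, then the sulfur is hydrolysed off and the ketone is reduced and acetylated.
Stereochemistry: C-3 from enantioselective deprotonation of 4-methylcyclohexanone; C-4/C-5 from ylide cyclopropanation anti to that methyl; C-1′ from (R)-citronellal, whose ten carbons become C-7, C-8 and the whole side chain; C-8 by equilibration next to the C-1 ketone; C-1 by hydride attack anti to the C-8 side chain.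

Key step: step 7

Assumption (step 1): the sense of induction of the chiral lithium amide is taken to follow that known for 4-tert-butylcyclohexanone, so that the (S,S)-amide gives the (R)-enol ether; if the sense is the opposite, the (R,R)-amide is used.
Assumption (step 9): in ketone 20 the C-8 centre is epimerisable, and the epimer with H-8 anti to the cyclopropane methylene (8S, as in the target) is taken to be the one favoured on protonation and equilibration.

**Route**

Step 1
Reactants: 1 4-methylcyclohexanone
Product: 3 (R)-trimethyl[(4-methylcyclohex-1-en-1-yl)oxy]silane, via lithium enolate 2 (not isolated)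
Conditions: LiN[(S)-CH(CH3)Ph]2 (from (S,S)-bis(1-phenylethyl)amine and n-BuLi), TMSCl (internal quench), THF, −78 °C
Reagents that add atoms: chlorotrimethylsilane, C[Si](C)(C)Cl
Why: Desymmetrising deprotonation with a C2-symmetric chiral lithium amide and internal silyl quench (enantioselective enolisation) removes one of the two enantiotopic axial α-protons and so fixes the methyl-bearing centre (future C-3) as R; residual antipode should be removable after step 7 as a diastereomer.

Step 2
Reactants: 3 (R)-trimethyl[(4-methylcyclohex-1-en-1-yl)oxy]silane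
Product: 4 (R)-4-methylcyclohex-2-en-1-one
Conditions: Pd(OAc)2 (10 mol %), O2 (1 atm), DMSO, rt
Reagents that add atoms: none
Why: Saegusa–Ito oxidation: the palladium enolate formed from the silyl enol ether undergoes β-hydride elimination on the silylated side only, which places the enone double bond next to the existing stereocentre without touching it under neutral conditions.

Step 3
Reactants: 4 (R)-4-methylcyclohex-2-en-1-one
Product: 5 (1S,5R,6S)-5-methylbicyclo[4.1.0]heptan-2-one
Conditions: Me3S(O)I, NaH, DMSO, rt
Reagents that add atoms: trimethylsulfoxonium iodide, C[S+](C)(C)=O.[I-]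
Why: Corey–Chaykovsky cyclopropanation: conjugate addition of dimethylsulfoxonium methylide to the enone β-carbon anti to the adjacent methyl group and 3-exo-tet closure of the enolate should give the cis-fused cyclopropane trans to the methyl group (future C-4 and C-5, both S).

Step 4
Reactants: 5 (1S,5R,6S)-5-methylbicyclo[4.1.0]heptan-2-one
Product: 7 (1S,5R,6S)-5-methyl-3-(phenylsulfanyl)bicyclo[4.1.0]heptan-2-one (both epimers at C-3 of the bicycle), via lithium enolate 6 (not isolated)
Conditions: LiN(i-Pr)2 (2 equiv), THF, −78 °C; PhSO2SPh, −78 to 0 °C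
Reagents that add atoms: S-phenyl benzenethiosulfonate, O=S(=O)(Sc1ccccc1)c1ccccc1
Why: Enolate sulfenylation with a thiosulfonate: only C-3 of the bicycle can be enolised because the other α-carbon is the cyclopropane bridgehead, so the phenylthio helper (enolate- and carbanion-stabilising group, later the latent ketone) goes regiospecifically to the future C-1; its new centre forms as an epimer mixture and is erased in step 7.

Step 5
Reactants: 8 (R)-citronellal
Product: 10 (R)-3,7-dimethyloct-6-en-1-yne, via alkenyl nonaflate 9 (not isolated)
Conditions: n-C4F9SO2F, phosphazene base P2-Et, DMF, −20 °C to rt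
Reagents that add atoms: none
Why: One-pot enol nonaflate formation and base-induced anti elimination turns the CH2–CHO terminus into C≡CH with all ten carbons kept; the stereocentre is β to the carbonyl and cannot be enolised, and in the product the acetylenic proton is removed in preference to the propargylic one.

Step 6
Reactants: 10 (R)-3,7-dimethyloct-6-en-1-yne
Product: 12 methyl (R)-4,8-dimethylnon-7-en-2-ynoate, via lithium acetylide 11 (not isolated)
Conditions: n-BuLi, THF, −78 °C; ClCO2Me, −78 to 0 °C
Reagents that add atoms: methyl chloroformate, COC(=O)Cl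
Why: C-Acylation of the lithium acetylide with a chloroformate gives the 2-alkynoate (its ester carbon is the future C-11); the propargylic stereocentre is not deprotonated because the terminal C–H is far more acidic.

Step 7
Reactants: 7 (1S,5R,6S)-5-methyl-3-(phenylsulfanyl)bicyclo[4.1.0]heptan-2-one and 12 methyl (R)-4,8-dimethylnon-7-en-2-ynoate
Product: 17 methyl (1S,7R,8S)-7-methyl-4-[(2R)-6-methylhept-5-en-2-yl]-5-(phenylsulfanyl)-2-(trifluoromethanesulfonyloxy)bicyclo[6.1.0]nona-2,4-diene-3-carboxylate (ring A dienyl triflate), via sodium enolate 13 (not isolated), via allenolate 14 (not isolated), via cyclobutene alkoxide 15 (not isolated), via ring-expanded enolate 16 (not isolated)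
Conditions: NaH, THF, 0 °C; 12 (1.1 equiv), THF–DMF, 0 °C to rt; PhNTf2, 0 °C to rt
Reagents that add atoms: N-phenyl-bis(trifluoromethanesulfonimide), O=S(=O)(N(c1ccccc1)S(=O)(=O)C(F)(F)F)C(F)(F)F
Why: Proposed new method: sodium enolate 13, stabilised and softened by sulfur, adds to the β-carbon of ynoate 12 (bond C-1–C-8); the ester allenolate 14, which has no enolisable proton beside it, closes through its α-carbon onto the cyclopropyl ketone (bond C-6–C-7, 4-exo-trig aldol) to the cyclobutene alkoxide 15, and 15 collapses by retro-aldol cleavage of the old C-6–C-1 bond to the vinylogous β-keto ester enolate 16, which is O-sulfonylated at the C-6 oxygen. The closest known reactions are the two-carbon ring expansions of cyclic β-keto esters and β-keto sulfones with acetylenic esters and the acyl-alkylation of arynes, which run through the same conjugate addition, aldol closure and fragmentation; an α-sulfenyl ketone as pronucleophile and a β-branched 2-alkynoate as acceptor go beyond them. Ring A is therefore not closed by a medium-ring cyclisation: the only ring closure is the four-membered one, and the eight-membered ring arises when the 6–4 fused bicycle opens, the two inserted carbons C-7 and C-8 coming from the alkyne. No stereocentre is created, since C-1, C-6, C-7 and C-8 all end trigonal; C-3, C-4, C-5 and C-1′ are spectators, and both new ring alkenes should be Z because the delocalised anion 16 can relax within the eight-membered ring. The regiochemistry rests on two substrate features: ketone 7 enolises only toward the sulfur-bearing carbon (the other α-carbon is the cyclopropane bridgehead C-5), and the ynoate is attacked at its β-carbon, so that its α-carbon, which carries the future lactone carbonyl C-11, ends on C-6. The selectivity that must be secured is conjugate addition over proton transfer from the propargylic C-1′–H of 12 (ynoate–allenoate isomerisation); the low basicity of the thio-enolate and the aprotic medium are relied on for this, and the fragmentation is driven by the change from an alkoxide in a strained ring to a doubly stabilised enolate.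

Step 8
Reactants: 17 ring A dienyl triflate
Product: 19 butenolide enol thioether (rings A, B and C closed; C-1(SPh)=C-8; 3R,4S,5S,1′R), via hydroxymethyl dienoate 18 (not isolated)
Conditions: Bu3SnCH2OH, Pd(PPh3)4 (cat.), LiCl, 1,4-dioxane, 100 °C
Reagents that add atoms: (tributylstannyl)methanol, CCCC[Sn](CCCC)(CCCC)CO
Why: Stille cross-coupling of the activated β-triflyloxy enoate with a hydroxymethylstannane proceeds with retention of alkene geometry, and the resulting γ-hydroxy Z-enoate lactonises (5-exo-trig acyl substitution) to ring B; the vinyl sulfide and the trisubstituted olefin are inert and no stereocentre is formed.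

Step 9
Reactants: 19 butenolide enol thioether
Product: 20 C-1 ketone (3R,4S,5S,8S,1′R)
Conditions: HgCl2, MeCN–H2O (4:1), 60 °C
Reagents that add atoms: water, O
Why: Thiophilic, HgCl2-assisted hydrolysis of the enol thioether (the unmasking half of a 1,2-carbonyl transposition): C-8 is protonated, water adds to the C-1 thionium ion and the thiol is captured by mercury, so the phenylthio helper leaves and C-1 becomes the ketone; the new C-8 centre, α to the ketone and allylic to the butenolide, equilibrates under the acidic conditions and is expected (assumption above) to settle as 8S, while protonation at C-6 is disfavoured because that carbon is the electron-poor β-carbon of the butenolide.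

Step 10
Reactants: 20 C-1 ketone
Product: 21 C-1 alcohol (1R,3R,4S,5S,8S,1′R)
Conditions: NaBH4, CeCl3·7H2O, MeOH, −78 °C
Reagents that add atoms: none
Why: Luche-type borohydride reduction: the cerium-activated ketone is reduced at low temperature without enolisation of C-8 and without touching the butenolide or the olefin, and hydride should attack C-1 from the face opposite the adjacent branched C-8 side chain, giving the cis (1R,8S) alcohol.

Step 11
Reactants: 21 C-1 alcohol
Product: 22 CNP0018922.1 (target, 1R,3R,4S,5S,8S,1′R acetate)
Conditions: Ac2O, pyridine, DMAP (cat.), CH2Cl2, rt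
Reagents that add atoms: acetic anhydride, CC(=O)OC(C)=O
Why: DMAP-catalysed O-acylation of the secondary alcohol with retention at C-1 completes the target.

**Compound list**

1 | 4-methylcyclohexanone | CC1CCC(=O)CC1 | starting material
2 | lithium (R)-4-methylcyclohex-1-en-1-olate (not isolated) | [Li+].[O-]C1=CC[C@H](C)CC1 | intermediate
3 | (R)-trimethyl[(4-methylcyclohex-1-en-1-yl)oxy]silane | C[Si](C)(C)OC1=CC[C@H](C)CC1 | intermediate
4 | (R)-4-methylcyclohex-2-en-1-one | O=C1C=C[C@H](C)CC1 | intermediate
5 | (1S,5R,6S)-5-methylbicyclo[4.1.0]heptan-2-one | O=C1CC[C@@H](C)[C@@H]2C[C@H]12 | intermediate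
6 | lithium (1S,5R,6S)-5-methylbicyclo[4.1.0]hept-2-en-2-olate (not isolated) | [Li+].[O-]C1=CC[C@@H](C)[C@@H]2C[C@H]12 | intermediate
7 | (1S,5R,6S)-5-methyl-3-(phenylsulfanyl)bicyclo[4.1.0]heptan-2-one (C-3 epimers) | O=C1C(Sc2ccccc2)C[C@@H](C)[C@@H]2C[C@H]12 | intermediate
8 | (R)-citronellal, (R)-3,7-dimethyloct-6-enal | C[C@H](CCC=C(C)C)CC=O | starting material
9 | (3R)-3,7-dimethylocta-1,6-dien-1-yl nonafluorobutane-1-sulfonate (E/Z mixture, not isolated) | C[C@H](CCC=C(C)C)C=COS(=O)(=O)C(F)(F)C(F)(F)C(F)(F)C(F)(F)F | intermediate
10 | (R)-3,7-dimethyloct-6-en-1-yne | C[C@H](CCC=C(C)C)C#C | intermediate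
11 | lithium acetylide of 10 (not isolated) | C[C@H](CCC=C(C)C)C#[C-].[Li+] | intermediate
12 | methyl (R)-4,8-dimethylnon-7-en-2-ynoate | C[C@H](CCC=C(C)C)C#CC(=O)OC | intermediate
13 | sodium (1S,5R,6S)-5-methyl-3-(phenylsulfanyl)bicyclo[4.1.0]hept-2-en-2-olate (not isolated) | [Na+].[O-]C1=C(Sc2ccccc2)C[C@@H](C)[C@@H]2C[C@H]12 | intermediate
14 | sodium allenolate from conjugate addition: C-1 quaternary (SPh), C-8=C-7=C(O−)OMe, C-6 ketone (C-1 epimers, not isolated) | O=C1C(Sc2ccccc2)(C(=C=C([O-])OC)[C@H](C)CCC=C(C)C)C[C@@H](C)[C@@H]2C[C@H]12.[Na+] | intermediate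
15 | sodium cyclobutene alkoxide: cyclobutene C-1–C-8=C-7–C-6 cis-fused to the six-membered ring, O− on C-6 (not isolated) | C12(Sc3ccccc3)C[C@@H](C)[C@@H]3C[C@@H]3C1([O-])C(C(=O)OC)=C2[C@H](C)CCC=C(C)C.[Na+] | intermediate
16 | sodium enolate of the ring-expanded β-keto ester: C-6(O−)=C-7(CO2Me)–C-8(side chain)=C-1(SPh) (not isolated) | C1[C@@H](C)[C@@H]2C[C@@H]2/C([O-])=C(/C(=O)OC)C(/[C@H](C)CCC=C(C)C)=C1/Sc1ccccc1.[Na+] | intermediate
17 | methyl (1S,7R,8S)-7-methyl-4-[(2R)-6-methylhept-5-en-2-yl]-5-(phenylsulfanyl)-2-(trifluoromethanesulfonyloxy)bicyclo[6.1.0]nona-2,4-diene-3-carboxylate | C1[C@@H](C)[C@@H]2C[C@@H]2/C(OS(=O)(=O)C(F)(F)F)=C(/C(=O)OC)C(/[C@H](C)CCC=C(C)C)=C1/Sc1ccccc1 | intermediate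
18 | methyl (1S,7R,8S)-2-(hydroxymethyl)-7-methyl-4-[(2R)-6-methylhept-5-en-2-yl]-5-(phenylsulfanyl)bicyclo[6.1.0]nona-2,4-diene-3-carboxylate (not isolated) | C1[C@@H](C)[C@@H]2C[C@@H]2/C(CO)=C(/C(=O)OC)C(/[C@H](C)CCC=C(C)C)=C1/Sc1ccccc1 | intermediate
19 | butenolide enol thioether: target skeleton with C-1(SPh)=C-8 in place of CH(OAc)–CH (3R,4S,5S,1′R) | C1[C@@H](C)[C@@H]2C[C@@H]2C2=C(C(=O)OC2)C(/[C@H](C)CCC=C(C)C)=C1/Sc1ccccc1 | intermediate
20 | C-1 ketone of the target skeleton (3R,4S,5S,8S,1′R) | O=C1C[C@@H](C)[C@@H]2C[C@@H]2C2=C(C(=O)OC2)[C@@H]1[C@H](C)CCC=C(C)C | intermediate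
21 | C-1 alcohol, deacetyl target (1R,3R,4S,5S,8S,1′R) | O[C@@H]1C[C@@H](C)[C@@H]2C[C@@H]2C2=C(C(=O)OC2)[C@@H]1[C@H](C)CCC=C(C)C | intermediate
22 | CNP0018922.1, C-1 acetate (1R,3R,4S,5S,8S,1′R) | CC(=O)O[C@@H]1C[C@@H](C)[C@@H]2C[C@@H]2C2=C(C(=O)OC2)[C@@H]1[C@H](C)CCC=C(C)C | target

**Count and risks**

Total step count: 11. Longest linear sequence: 9 steps (steps 1–4 and 7–11; the ynoate branch, steps 5–6, joins at step 7).

Steps most likely to fail:

Step 7. What may go wrong: proton transfer from the propargylic C-1′–H of 12 to enolate 13 (isomerisation of the ynoate to an allenoate and erosion of C-1′) outrunning conjugate addition, or reversal of the conjugate addition before the allenolate closes onto the hindered cyclopropyl ketone. The fallback uses known chemistry and no base: it sets out from 7 (with 12) and comes back at 17. Ketone 7 is silylated (TMSOTf, Et3N, CH2Cl2) to the trimethylsilyl enol ether F1. F1 undergoes the acid-catalysed stepwise [2+2] cycloaddition of silyl enol ethers with alkynoates (Tf2NH cat. or EtAlCl2, CH2Cl2, −78 °C), the oxygen-activated carbon attacking the ynoate β-carbon, to give the silyloxycyclobutene F2. Bu4NF in THF then releases the alkoxide, which opens by the same retro-aldol cleavage to the tetrabutylammonium enolate F3, and F3 is triflated in the same flask with PhNTf2 to give 17.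

Step 9. What may go wrong: equilibration at C-8 settling mainly on the epimer with the side chain on the face of the cyclopropane hydrogens (8R), so that the material entering step 10 has the wrong C-8 configuration. The fallback sets out from 20 (as its epimer mixture) and comes back at 21, replacing step 10; no further compound is needed (F0). It is a Noyori asymmetric hydrogenation run as a dynamic kinetic resolution (RuCl2[(S)-xylbinap][(S)-daipen] or its enantiomer, whichever is matched to the 1R carbinol, t-BuOK cat., i-PrOH, H2). The base interconverts the C-8 epimers while the catalyst reduces only the one that leads to the cis alcohol, so that C-8 and C-1 are set together under catalyst control instead of by the ground-state preference of the ketone.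

Step 10. What may go wrong: hydride delivery on the same face as the C-8 side chain, giving the C-1 epimer. The fallback sets out from 20 and comes back at 22, replacing step 11. The reduction product is accepted as the C-1 epimeric alcohol F4, which is inverted in a Mitsunobu reaction with acetic acid (PPh3, DIAD, AcOH, toluene, 0 °C to rt); the acetate is introduced with inversion at C-1 and the target is reached directly.

Further compounds
F1 | step 7 | trimethyl{[(1S,5R,6S)-5-methyl-3-(phenylsulfanyl)bicyclo[4.1.0]hept-2-en-2-yl]oxy}silane | C[Si](C)(C)OC1=C(Sc2ccccc2)C[C@@H](C)[C@@H]2C[C@H]12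
F2 | step 7 | silyloxycyclobutene (O-trimethylsilyl ether of alkoxide 15) | C12(Sc3ccccc3)C[C@@H](C)[C@@H]3C[C@@H]3C1(O[Si](C)(C)C)C(C(=O)OC)=C2[C@H](C)CCC=C(C)C
F3 | step 7 | tetrabutylammonium salt of the ring-expanded enolate (anion of 16) | C1[C@@H](C)[C@@H]2C[C@@H]2/C([O-])=C(/C(=O)OC)C(/[C@H](C)CCC=C(C)C)=C1/Sc1ccccc1.CCCC[N+](CCCC)(CCCC)CCCC
F0 | step 9 | none | none
F4 | step 10 | C-1 epimer of alcohol 21 (1S,3R,4S,5S,8S,1′R) | O[C@H]1C[C@@H](C)[C@@H]2C[C@@H]2C2=C(C(=O)OC2)[C@@H]1[C@H](C)CCC=C(C)C
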